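The autumn and midnight runs showed me one regularity before I turned to the flask.

| flask | starting material | remark | time |
|---|---|---|---|
| autumn | 0.14 M | run made earlier |  |
| midnight | 0.22 M | run made earlier |  |
| flask | 0.10 M |  | 1.5 h |

| run | time / min | target / % |
|---|---|---|
| autumn | 1.00 | 72.6 |
| autumn | 2.50 | 79.1 |
| autumn | 6.00 | 74.9 |
| autumn | 15.0 | 61.7 |
| autumn | 40.0 | 29.5 |
| autumn | 120 | 11.3 |
| midnight | 1.00 | 72.0 |
| midnight | 2.50 | 79.2 |
| midnight | 6.00 | 76.4 |
| midnight | 15.0 | 68.0 |
| midnight | 40.0 | 43.2 |
| midnight | 120 | 9.3 |

(readings scatter by 0.5 percentage points)

- percentages count the starting material that a species holds: one self-condensation product or side product counts as two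
- target is meant together with its crystals
- solid, in amounts per volume of the solution: crystals
- the numbers in the tables scatter by 0.5 percentage points (one standard deviation)
- what may be going on: starting material <-> target; 2 starting material -> self-condensation product; starting material + target -> side product; crystals <-> target

- the moment within 1.5 h at which there is most target, in min
- the amount of target, in percent of the starting material charged, at that time

Between 6.00 min and 15.0 min, the autumn run lost target at 0.00205 M min⁻¹ as read. The midnight run lost it at 0.00205 M min⁻¹ as read, though its charge was larger. I called this fall of c(target) per minute between those readings the drain; over that stretch it looked like a zero-order loss.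

I then turned the question round. What would a late best in the flask have needed? The charge divided by the drain gives a drain time. The midnight run's was 107 min, yet its readings were already falling after 2.50 min. So I reasoned that a late best needed a drain time beyond that. With the same drain, my estimate for the flask was 48.7 min, about half of it, so I expected the flask's best to come early, near or before 2.50 min.

The forecast said 2.1 min and 76 %, reasoning that “crystals hold dissolved target at saturation”.

The flask reached its best, 79.0 %, at 1.99 min, and both forecast values held within their margins. At that moment, crystals held 18.8 % of the charge. Starting from that best, the drain time put target in the flask at 64.6 % after 0.150 h, and the flask held 65.5 % of target, with crystals at 5.89 %.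

    starting material ⇌ target (K = 7.42, k = 2.14 min⁻¹)
    2 starting material → self-condensation product (k = 0.250 L mol⁻¹ min⁻¹)
    starting material + target → side product (k = 2.27 L mol⁻¹ min⁻¹)
    crystals ⇌ target, rate k4*(cs4 - [target]) while solid is left; crystals form when [target] > cs4 (solubility = 0.0600 M, k = 5.23 min⁻¹)

For the same flask left until 25 min, the drain time gave 31.8 % of target. The simulation gave 42.1 % of target, with crystals at 0 %.

(Readings and results were generated by integration for substances that don't exist, noise included.)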